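**Plan** (ring locants O1, C2–C6; side chain C1'–C15'; TBS = tert-butyldimethylsilyl)

- In the ring O1/C2–C6, C6 carries O1 and the C5 methylene, C3=C4 is cis and C2 is at the acid oxidation level. O1–C6 is therefore a latent aldehyde carbonyl and C2–C5 a latent 1-oxygenated butadiene.
- Retrosynthesis: the lactone is taken back to its 2-methoxy-5,6-dihydro-2H-pyran, and C5–C6 and O1–C2 are cut together (retro oxa-[4+2]) to aldehyde 16 and 1-methoxybutadiene.
- The chain is then cut at the carbinol–CH2 bonds C2'–C1', C4'–C3' and C6'–C5', back to 1-decanol and three molecules of allyl acetate.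
- Forward: the chain grows from the nonyl end by three rounds of [Ir(cod)Cl]2/Cl,MeO-BIPHEP-catalysed allylation at the alcohol oxidation level, each followed by ozonolysis. The ring is formed last, then oxidised to the lactone and desilylated.
- Stereochemistry: C6', C4' and C2' come from the one [Ir(cod)Cl]2/Cl,MeO-BIPHEP system with alternating ligand antipodes (R, S, R) for the all-anti array. C6 comes from the chiral [CrCl(L)] catalyst in the ring-forming step.

Key step: step 9

Assumption: the ligand and catalyst antipodes are chosen by the recalled sense of induction of these catalyst families ([Ir(cod)Cl]2 with (R)-Cl,MeO-BIPHEP: Re-face allylation; (1R,2S)-[CrCl(L)]: Re-face cycloaddition). This should be confirmed on the first intermediate; if a sense is opposite, the antipode is used and the route is otherwise unchanged.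

**Step 1**
Reactants: 1 1-decanol; 2 allyl acetate
Product: 4 (4S)-tridec-1-en-4-ol, via decanal 3 (not isolated)
Conditions: [Ir(cod)Cl]2 (2.5 mol %), (R)-Cl,MeO-BIPHEP (5 mol %), 4-chloro-3-nitrobenzoic acid (10 mol %), Cs2CO3 (20 mol %), THF, 100 °C, sealed tube
Reagents that add atoms: none
Why: Krische-type transfer-hydrogenative carbonyl allylation, in which the cyclometalated π-allyl C,O-benzoate complex formed in situ from [Ir(cod)Cl]2, the ligand, the nitrobenzoic acid and allyl acetate dehydrogenates 1 to decanal 3 and allylates it, the (R)-ligand being expected to direct addition to the Re face and set C6' as (S).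

**Step 2**
Reactants: 4 (4S)-tridec-1-en-4-ol
Product: 6 (3S)-dodecane-1,3-diol, via secondary ozonide 5 (not isolated)
Conditions: O3, CH2Cl2, −78 °C; then NaBH4, MeOH, −78 °C to rt
Reagents that add atoms: ozone, O=[O+][O-]
Why: Ozonolysis of the terminal alkene gives the secondary ozonide, which borohydride cleaves reductively straight to the primary alcohol (the excised carbon leaving as methanol), so the chain returns to the alcohol level for the next allylation and the carbinol stereocentre is untouched.

**Step 3**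
Reactants: 6 (3S)-dodecane-1,3-diol; 2 allyl acetate
Product: 8 (4S,6S)-pentadec-1-ene-4,6-diol, via hydroxy aldehyde 7 (not isolated)
Conditions: [Ir(cod)Cl]2 (2.5 mol %), (S)-Cl,MeO-BIPHEP (5 mol %), 4-cyano-3-nitrobenzoic acid (10 mol %), Cs2CO3 (20 mol %), THF, 100 °C, sealed tube
Reagents that add atoms: none
Why: Protecting-group-free Krische-type allylation of a 1,3-glycol, in which the primary carbinol is dehydrogenated much faster than the secondary one to the transient β-hydroxy aldehyde 7, and the (S)-ligand is expected to direct allylation of 7 on the Si face, setting C4' 1,3-anti to C6' under catalyst control.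

**Step 4**
Reactants: 8 (4S,6S)-pentadec-1-ene-4,6-diol
Product: 9 (4S,6S)-4,6-bis(tert-butyldimethylsilyloxy)pentadec-1-ene
Conditions: TBSOTf (2.4 equiv), 2,6-lutidine, CH2Cl2, 0 °C
Reagents that add atoms: tert-butyldimethylsilyl trifluoromethanesulfonate (TBSOTf), CC(C)(C)[Si](C)(C)OS(=O)(=O)C(F)(F)F
Why: Standard bis-silylation with the reactive silyl triflate masks both secondary carbinols so that the later aldehydes carry no free hydroxyl.

**Step 5**
Reactants: 9 (4S,6S)-4,6-bis(tert-butyldimethylsilyloxy)pentadec-1-ene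
Product: 11 (3S,5S)-3,5-bis(tert-butyldimethylsilyloxy)tetradecan-1-ol, via secondary ozonide 10 (not isolated)
Conditions: O3, CH2Cl2, −78 °C; then NaBH4, MeOH, −78 °C to rt
Reagents that add atoms: ozone, O=[O+][O-]
Why: The same ozonolysis with borohydride cleavage of the ozonide as in step 2 shortens the allyl group to the 2-hydroxyethyl terminus; silyl ethers are inert to ozone and borohydride.

**Step 6**
Reactants: 11 (3S,5S)-3,5-bis(tert-butyldimethylsilyloxy)tetradecan-1-ol; 2 allyl acetate
Product: 13 (4R,6S,8S)-6,8-bis(tert-butyldimethylsilyloxy)heptadec-1-en-4-ol, via silyloxy aldehyde 12 (not isolated)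
Conditions: [Ir(cod)Cl]2 (2.5 mol %), (R)-Cl,MeO-BIPHEP (5 mol %), 4-chloro-3-nitrobenzoic acid (10 mol %), Cs2CO3 (20 mol %), THF, 100 °C, sealed tube
Reagents that add atoms: none
Why: Third round of the Krische-type allylation, now with the (R)-ligand, expected to add allyl to the Re face of transient aldehyde 12 and set C2' 1,3-anti to C4'; the β-silyloxy aldehyde never accumulates, which limits β-elimination.

**Step 7**
Reactants: 13 (4R,6S,8S)-6,8-bis(tert-butyldimethylsilyloxy)heptadec-1-en-4-ol
Product: 14 (4R,6R,8S)-4,6,8-tris(tert-butyldimethylsilyloxy)heptadec-1-ene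
Conditions: TBSOTf (1.3 equiv), 2,6-lutidine, CH2Cl2, 0 °C
Reagents that add atoms: tert-butyldimethylsilyl trifluoromethanesulfonate (TBSOTf), CC(C)(C)[Si](C)(C)OS(=O)(=O)C(F)(F)F
Why: Routine silylation of the remaining secondary carbinol gives a uniformly protected, non-coordinating chain for the cycloaddition.

**Step 8**
Reactants: 14 (4R,6R,8S)-4,6,8-tris(tert-butyldimethylsilyloxy)heptadec-1-ene
Product: 16 (3S,5R,7S)-3,5,7-tris(tert-butyldimethylsilyloxy)hexadecanal, via secondary ozonide 15 (not isolated)
Conditions: O3, CH2Cl2, −78 °C; then PPh3, −78 °C to rt; used after short filtration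
Reagents that add atoms: ozone, O=[O+][O-]
Why: Ozonolysis with phosphine reduction stops at the aldehyde, which has no α-stereocentre to epimerise and is used without storage.

**Step 9**
Reactants: 16 (3S,5R,7S)-3,5,7-tris(tert-butyldimethylsilyloxy)hexadecanal; 17 (E)-1-methoxybuta-1,3-diene
Product: 18 (2R,6S)-2-methoxy-6-[(2R,4R,6S)-2,4,6-tris(tert-butyldimethylsilyloxy)pentadecyl]-5,6-dihydro-2H-pyran (cis)
Conditions: (1S,2R)-[CrCl(L)] (5 mol %; L = dianion of 2-(1-adamantyl)-6-{[(2-hydroxy-2,3-dihydro-1H-inden-1-yl)imino]methyl}-4-methylphenol), 17 (3 equiv), 4 Å molecular sieves, minimal t-BuOMe, rt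
Reagents that add atoms: none
Why: The trivalent chromium Lewis acid binds the formyl oxygen of 16 and diene 17 adds in a concerted, asynchronous oxa-[4+2] cycloaddition, its unsubstituted terminus (future C5) bonding to the formyl carbon (future C6) while the carbonyl oxygen (O1) bonds to the methoxy-bearing terminus (future C2); the closest known reaction type is the hetero-Diels–Alder reaction of 1-alkoxybutadienes with aliphatic aldehydes under tridentate Schiff base [CrCl(L)] catalysis. The dihydropyran ring (O1, C2–C6) is closed in one intermolecular [4π+2π] event, so C5–C6 is a ring bond from the moment it forms and C3=C4 is born cis inside the ring. C6 is set by the catalyst, whose (1S,2R) ligand is expected to expose the Si face of the aldehyde and give the (6S) centre, 1,3-anti to C2'; the intrinsic 1,3-anti preference of β-silyloxy aldehydes in Lewis-acid-promoted additions points the same way, so the pairing should be matched. C2 should arise cis to the side chain from the endo transition state and is of no consequence, because it becomes the carbonyl carbon in step 11. The step needs regioselectivity, secured by the polarisation of the diene (nucleophilic at the terminus remote from OMe); facial selectivity, which rests on the catalyst; and chemoselectivity, secured because the formyl group is the only π-electrophile in 16 and all three carbinols are masked as non-coordinating silyl ethers.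

**Step 10**
Reactants: 18 (2R,6S)-2-methoxy-6-[(2R,4R,6S)-2,4,6-tris(tert-butyldimethylsilyloxy)pentadecyl]-5,6-dihydro-2H-pyran
Product: 19 (6S)-6-[(2R,4R,6S)-2,4,6-tris(tert-butyldimethylsilyloxy)pentadecyl]-5,6-dihydro-2H-pyran-2-ol (anomer mixture)
Conditions: PPTS (cat.), acetone/H2O 10:1, rt
Reagents that add atoms: water, O
Why: Mild acid ionises the allylic acetal to the allyl-stabilised oxocarbenium ion, which water traps as the lactol (acetal hydrolysis); pyridinium tosylate is too weak to cleave secondary TBS ethers.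

**Step 11**
Reactants: 19 (6S)-6-[(2R,4R,6S)-2,4,6-tris(tert-butyldimethylsilyloxy)pentadecyl]-5,6-dihydro-2H-pyran-2-ol
Product: 20 (6S)-6-[(2R,4R,6S)-2,4,6-tris(tert-butyldimethylsilyloxy)pentadecyl]-5,6-dihydro-2H-pyran-2-one
Conditions: activated MnO2 (excess), CH2Cl2, rt
Reagents that add atoms: none
Why: MnO2 oxidises the allylic lactol selectively to the α,β-unsaturated δ-lactone (allylic oxidation), and no other free hydroxyl is present.

**Step 12**
Reactants: 20 (6S)-6-[(2R,4R,6S)-2,4,6-tris(tert-butyldimethylsilyloxy)pentadecyl]-5,6-dihydro-2H-pyran-2-one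
Product: 21 (6S)-6-[(2S,4R,6S)-2,4,6-trihydroxypentadecyl]-5,6-dihydro-2H-pyran-2-one (target)
Conditions: aq. HF (48 %), MeCN, 0 °C to rt; NaHCO3 quench
Reagents that add atoms: none
Why: Global acidic desilylation removes the three secondary TBS ethers without opening the lactone and without the base-mediated oxa-Michael addition of the C2' hydroxyl to C4; no stereocentre is touched.

**Compound list**

1 | 1-decanol | CCCCCCCCCCO | starting material
2 | allyl acetate | CC(=O)OCC=C | starting material
3 | decanal (not isolated) | CCCCCCCCCC=O | intermediate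
4 | (4S)-tridec-1-en-4-ol | CCCCCCCCC[C@H](O)CC=C | intermediate
5 | (2S)-1-(1,2,4-trioxolan-3-yl)undecan-2-ol (ring-carbon epimers; not isolated) | CCCCCCCCC[C@H](O)CC1OCOO1 | intermediate
6 | (3S)-dodecane-1,3-diol | CCCCCCCCC[C@H](O)CCO | intermediate
7 | (3S)-3-hydroxydodecanal (not isolated) | CCCCCCCCC[C@H](O)CC=O | intermediate
8 | (4S,6S)-pentadec-1-ene-4,6-diol | CCCCCCCCC[C@H](O)C[C@@H](O)CC=C | intermediate
9 | (4S,6S)-4,6-bis(tert-butyldimethylsilyloxy)pentadec-1-ene | CCCCCCCCC[C@H](O[Si](C)(C)C(C)(C)C)C[C@@H](O[Si](C)(C)C(C)(C)C)CC=C | intermediate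
10 | 3-[(2R,4S)-2,4-bis(tert-butyldimethylsilyloxy)tridecyl]-1,2,4-trioxolane (ring-carbon epimers; not isolated) | CCCCCCCCC[C@H](O[Si](C)(C)C(C)(C)C)C[C@@H](O[Si](C)(C)C(C)(C)C)CC1OCOO1 | intermediate
11 | (3S,5S)-3,5-bis(tert-butyldimethylsilyloxy)tetradecan-1-ol | CCCCCCCCC[C@H](O[Si](C)(C)C(C)(C)C)C[C@@H](O[Si](C)(C)C(C)(C)C)CCO | intermediate
12 | (3R,5S)-3,5-bis(tert-butyldimethylsilyloxy)tetradecanal (not isolated) | CCCCCCCCC[C@H](O[Si](C)(C)C(C)(C)C)C[C@@H](O[Si](C)(C)C(C)(C)C)CC=O | intermediate
13 | (4R,6S,8S)-6,8-bis(tert-butyldimethylsilyloxy)heptadec-1-en-4-ol | CCCCCCCCC[C@H](O[Si](C)(C)C(C)(C)C)C[C@@H](O[Si](C)(C)C(C)(C)C)C[C@H](O)CC=C | intermediate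
14 | (4R,6R,8S)-4,6,8-tris(tert-butyldimethylsilyloxy)heptadec-1-ene | CCCCCCCCC[C@H](O[Si](C)(C)C(C)(C)C)C[C@@H](O[Si](C)(C)C(C)(C)C)C[C@H](O[Si](C)(C)C(C)(C)C)CC=C | intermediate
15 | 3-[(2S,4R,6S)-2,4,6-tris(tert-butyldimethylsilyloxy)pentadecyl]-1,2,4-trioxolane (ring-carbon epimers; not isolated) | CCCCCCCCC[C@H](O[Si](C)(C)C(C)(C)C)C[C@@H](O[Si](C)(C)C(C)(C)C)C[C@H](O[Si](C)(C)C(C)(C)C)CC1OCOO1 | intermediate
16 | (3S,5R,7S)-3,5,7-tris(tert-butyldimethylsilyloxy)hexadecanal | CCCCCCCCC[C@H](O[Si](C)(C)C(C)(C)C)C[C@@H](O[Si](C)(C)C(C)(C)C)C[C@H](O[Si](C)(C)C(C)(C)C)CC=O | intermediate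
17 | (E)-1-methoxybuta-1,3-diene | CO/C=C/C=C | starting material
18 | (2R,6S)-2-methoxy-6-[(2R,4R,6S)-2,4,6-tris(tert-butyldimethylsilyloxy)pentadecyl]-5,6-dihydro-2H-pyran | CCCCCCCCC[C@H](O[Si](C)(C)C(C)(C)C)C[C@@H](O[Si](C)(C)C(C)(C)C)C[C@H](O[Si](C)(C)C(C)(C)C)C[C@@H]1CC=C[C@H](OC)O1 | intermediate
19 | (6S)-6-[(2R,4R,6S)-2,4,6-tris(tert-butyldimethylsilyloxy)pentadecyl]-5,6-dihydro-2H-pyran-2-ol (anomer mixture) | CCCCCCCCC[C@H](O[Si](C)(C)C(C)(C)C)C[C@@H](O[Si](C)(C)C(C)(C)C)C[C@H](O[Si](C)(C)C(C)(C)C)C[C@@H]1CC=CC(O)O1 | intermediate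
20 | (6S)-6-[(2R,4R,6S)-2,4,6-tris(tert-butyldimethylsilyloxy)pentadecyl]-5,6-dihydro-2H-pyran-2-one | CCCCCCCCC[C@H](O[Si](C)(C)C(C)(C)C)C[C@@H](O[Si](C)(C)C(C)(C)C)C[C@H](O[Si](C)(C)C(C)(C)C)C[C@@H]1CC=CC(=O)O1 | intermediate
21 | (6S)-6-[(2S,4R,6S)-2,4,6-trihydroxypentadecyl]-5,6-dihydro-2H-pyran-2-one | CCCCCCCCC[C@H](O)C[C@@H](O)C[C@H](O)C[C@@H]1CC=CC(=O)O1 | target

**Step count and risks**

Total step count: 12. Longest linear sequence: 12 steps (from 1-decanol).

Steps most likely to fail:

1. Step 9. The cycloaddition of the bulky tris(silyloxy) aldehyde may be slow, so that the diene oligomerises first, or the catalyst may not override the substrate and facial selectivity at C6 is eroded. Fallback, from aldehyde 16: Brown allylation with (−)-Ipc2B(allyl), generated from (−)-Ipc2BOMe and CH2=CHCH2MgBr (Et2O, −78 °C; then NaOH, H2O2), should add allyl to the Si face and give (4S,6R,8R,10S)-6,8,10-tris(tert-butyldimethylsilyloxy)nonadec-1-en-4-ol F1. Acylation with acryloyl chloride (i-Pr2NEt, CH2Cl2, 0 °C) should give (4S,6R,8R,10S)-6,8,10-tris(tert-butyldimethylsilyloxy)nonadec-1-en-4-yl prop-2-enoate F2. Ring-closing metathesis with the second-generation Grubbs catalyst [RuCl2(=CHPh)(PCy3)(H2IMes)] in CH2Cl2 at reflux should then close the lactone through C3=C4, and the route is rejoined at lactone 20.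

2. Step 3. On the unprotected diol the secondary carbinol may also be dehydrogenated, or catalyst-directed anti selectivity may be insufficient. Fallback, from alcohol 4: silylation (TBSCl, imidazole, DMF) should give tert-butyldimethyl{[(4S)-tridec-1-en-4-yl]oxy}silane F3. Ozonolysis (O3, CH2Cl2, −78 °C; PPh3) should give (3S)-3-(tert-butyldimethylsilyloxy)dodecanal F4. Reagent-controlled Brown allylation with (−)-Ipc2B(allyl) (Et2O, −78 °C; NaOH, H2O2) should give (4S,6S)-6-(tert-butyldimethylsilyloxy)pentadec-1-en-4-ol F5. Silylation (TBSOTf, 2,6-lutidine) then rejoins the route at bis-silyl ether 9.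

3. Step 10. The lactol may open to the (Z)-hydroxy enal, which can isomerise to the E isomer and no longer close, and aqueous acid may partly remove silyl ethers. Fallback, from acetal 18: direct oxidation with mCPBA and BF3·OEt2 (CH2Cl2, −20 °C), in which the peracid captures the allylic oxocarbenium ion and the peroxy acetal fragments to the lactone, bypasses lactol 19 and rejoins the route at lactone 20; this fallback makes no new compound (F0).

**Further compounds**

F1 | step 9 | (4S,6R,8R,10S)-6,8,10-tris(tert-butyldimethylsilyloxy)nonadec-1-en-4-ol | CCCCCCCCC[C@H](O[Si](C)(C)C(C)(C)C)C[C@@H](O[Si](C)(C)C(C)(C)C)C[C@H](O[Si](C)(C)C(C)(C)C)C[C@@H](O)CC=C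
F2 | step 9 | (4S,6R,8R,10S)-6,8,10-tris(tert-butyldimethylsilyloxy)nonadec-1-en-4-yl prop-2-enoate | CCCCCCCCC[C@H](O[Si](C)(C)C(C)(C)C)C[C@@H](O[Si](C)(C)C(C)(C)C)C[C@H](O[Si](C)(C)C(C)(C)C)C[C@@H](OC(=O)C=C)CC=C
F3 | step 3 | tert-butyldimethyl{[(4S)-tridec-1-en-4-yl]oxy}silane | CCCCCCCCC[C@H](O[Si](C)(C)C(C)(C)C)CC=C
F4 | step 3 | (3S)-3-(tert-butyldimethylsilyloxy)dodecanal | CCCCCCCCC[C@H](O[Si](C)(C)C(C)(C)C)CC=O
F5 | step 3 | (4S,6S)-6-(tert-butyldimethylsilyloxy)pentadec-1-en-4-ol | CCCCCCCCC[C@H](O[Si](C)(C)C(C)(C)C)C[C@@H](O)CC=C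
F0 | step 10 | none | none
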